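The vessel is closed and stirred with the gas held, and I want to know what the oak flask holds at 1.0 h.

| flask | electrophile | free base | gas | remark | time |
|---|---|---|---|---|---|
| oak | 0.25 M | 0.125 M | 18 mM (held) | the very flask that is asked about, followed so far |  |
| larch | 0.17 M | 0.125 M | 18 mM (held) | run made earlier |  |
| flask | 0.25 M | 0.125 M | 18 mM (held) |  | 1.0 h |

- oak (time / min: electrophile / %, target / %): 1.00: 97.1, 1.5; 1.50: 97.9, 1.8; 2.50: 95.5, 4.2; 4.00: 94.8, 5.0; 8.00: 88.2, 9.5; 12.0: 83.9, 14.4
- larch (time / min: electrophile / %, target / %): 3.00: 95.8, 5.7; 6.00: 86.2, 12.2; 10.0: 81.5, 18.0; 15.0: 71.7, 27.6; 25.0: 55.1, 45.5; 40.0: 30.6, 68.3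

(readings scatter by 1 percentage point)

- how much electrophile the flask holds at 1.0 h, in percent of the electrophile charged
- how much target the flask holds at 1.0 h, in percent of the electrophile charged

- the analysis behind the earlier runs scatters by 1 percentage point, standard deviation
- at the start none of the gas is in solution

I compare two times: the time asked, and the clearing time, the time a flask needs to turn its entire charge of electrophile into target at the pace of its readings. The larch run reaches 68.3% target at 40.0 min, so its clearing time is 58.6 min. The oak readings, 14.4% at 12.0 min, give 83.3 min. That is 1.42 times as long, close to the 1.47 between the charges, so across these two runs the clearing time grows with the charge, an apparent zero order in electrophile.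

I scale from larch, whose last reading is large against the scatter of 1 percentage point. For the oak flask that gives 86.1 min, longer than the time asked. My reckoning is therefore 69.7% target and 30.3% electrophile.

The forecast differs, with 49% target and 50.5% electrophile, on the ground that “125 mM caps the flask at 50% of the electrophile”. The larch run has made target equal to 0.929 of its free base charge, so the readings do not test that cap.

The oak flask gives 72.3% target and 27.7% electrophile at 1.0 h.

    electrophile + nucleophile → acid set free + target (k = 20.0 L mol⁻¹ min⁻¹)
    nucleophile + acid set free ⇌ protonated nucleophile, settled at all times (K = 5600 L mol⁻¹)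
    acid set free + free base ⇌ salt of the base (K = 670 L mol⁻¹, k = 6.10 L mol⁻¹ min⁻¹)
    gas ⇌ nucleophile, rate k4*(csat - [nucleophile]) (kL = 0.330 min⁻¹)
    2 free base → self-condensation product (k = 2.20 L mol⁻¹ min⁻¹)

The free base of the oak flask then stands at 1.03% of its own charge. Scaled from the larch run to a neighbour flask charged with 1.0 M of electrophile, the clearing time is 345 min, which gives 17.4% target at 1.0 h, and that neighbour flask holds 23.2%.

(The data come from a simulation from invented constants; the scatter is artificial.)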